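In iridoid numbering (C1 acylal carbon, O2, C3=C4, ring-fusion C5/C9, carbocycle C6–C8, C10 on C8, C11 on C4) the oxygen ring conceals two aldehydes, C1 and C3, joined through C9–C5–C4. Excising the carbocycle atoms C9 and C5 from that chain leaves a 1,3-dicarbonyl, C1–C4–C3, so the ring is disconnected at C4–C5 and C1–C9. One de Mayo operation (enol–alkene [2+2] photocycloaddition, retro-aldol opening, lactol closure) of methyl diformylacetate on a C5=C9 cyclopentene makes both bonds, the pyran and the cis ring fusion. The precursor is an enantiopure cyclopent-2-en-1-ol with the C8 tertiary hydroxyl on the α face and the C10 and C7 silyl ethers on the β face.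

Key step: step 8

Remark: (3S)-3-methylpentanoic acid is taken as a commercial enantiopure acid; β is the face of H5/H9 in the target; C1 lactols and silyl acetals are drawn as the exo (1β) anomers, C1 being fixed only in step 13; TBS = tert-butyldimethylsilyl, TES = triethylsilyl, TBDPS = tert-butyldiphenylsilyl.

**Route**

Step 1
Reactants: 1 cyclopent-2-en-1-one; 2 formaldehyde (37% aqueous)
Product: 3 2-(hydroxymethyl)cyclopent-2-en-1-one
Conditions: imidazole (20 mol%), THF/1 M aq. NaHCO3, rt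
Reagents that add atoms: none
Why: Morita–Baylis–Hillman reaction, in which imidazole adds conjugately to the enone and the resulting enolate captures formaldehyde at the α-carbon (future C8) before the catalyst is eliminated; no stereocenter is formed.

Step 2
Reactants: 3 2-(hydroxymethyl)cyclopent-2-en-1-one
Product: 4 2-{[(tert-butyldimethylsilyl)oxy]methyl}cyclopent-2-en-1-one
Conditions: TBSCl, imidazole, CH2Cl2, 0 °C → rt
Reagents that add atoms: tert-butyldimethylsilyl chloride, CC(C)(C)[Si](C)(C)Cl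
Why: Silyl ether formation at the primary alcohol masks O10 for the borane reduction and installs the one alkyl silyl ether that is later removed selectively; no stereocenter is formed.

Step 3
Reactants: 4 2-{[(tert-butyldimethylsilyl)oxy]methyl}cyclopent-2-en-1-one
Product: 5 (1S)-2-{[(tert-butyldimethylsilyl)oxy]methyl}cyclopent-2-en-1-ol
Conditions: (R)-2-methyl-CBS-oxazaborolidine (10 mol%), BH3·SMe2, THF, −20 °C; then MeOH
Reagents that add atoms: none
Why: Corey–Bakshi–Shibata reduction, in which the α-substituted alkene arm of the enone acts as the large group so that the (R)-oxazaborolidine–borane complex should deliver hydride to the face giving the (S)-carbinol at C7 by reagent control.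

Step 4
Reactants: 5 (1S)-2-{[(tert-butyldimethylsilyl)oxy]methyl}cyclopent-2-en-1-ol
Product: 6 (1S)-1-[(tert-butyldimethylsilyl)oxy]-2-{[(tert-butyldimethylsilyl)oxy]methyl}cyclopent-2-ene
Conditions: TBSCl, imidazole, DMF, rt
Reagents that add atoms: tert-butyldimethylsilyl chloride, CC(C)(C)[Si](C)(C)Cl
Why: Silyl ether formation at the secondary allylic hydroxyl gives the bulky β-substituent at C7 that steers the epoxidation and later screens the β face of the cyclopentene; the C7 configuration is untouched.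

Step 5
Reactants: 6 (1S)-1-[(tert-butyldimethylsilyl)oxy]-2-{[(tert-butyldimethylsilyl)oxy]methyl}cyclopent-2-ene
Product: 7 (1S,2S,5S)-2-[(tert-butyldimethylsilyl)oxy]-1-{[(tert-butyldimethylsilyl)oxy]methyl}-6-oxabicyclo[3.1.0]hexane
Conditions: mCPBA, CH2Cl2/aq. NaHCO3, 0 °C
Reagents that add atoms: 3-chloroperoxybenzoic acid, OOC(=O)c1cccc(Cl)c1
Why: Prilezhaev epoxidation under substrate control: allylic strain with the C8 side chain should hold the C7 silyl ether pseudoaxial, so the peracid adds to the opposite (α) face and sets C8 (oxygen α, C10 β) and, transiently, C9.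

Step 6
Reactants: 7 (1S,2S,5S)-2-[(tert-butyldimethylsilyl)oxy]-1-{[(tert-butyldimethylsilyl)oxy]methyl}-6-oxabicyclo[3.1.0]hexane
Product: 10 (1R,5S)-5-[(tert-butyldimethylsilyl)oxy]-1-{[(tert-butyldimethylsilyl)oxy]methyl}cyclopent-2-en-1-ol, via hydroxy selenide 8 (not isolated), via selenoxide 9 (not isolated)
Conditions: (PhSe)2, NaBH4, EtOH, 0 → 50 °C; then THF, 30% aq. H2O2, pyridine, 0 °C → rt
Reagents that add atoms: none
Why: Epoxide-to-allylic-alcohol transposition by selenolate opening and selenoxide syn-elimination: the selenolate attacks the secondary C9 with inversion (SN2) so the C8–O bond and its configuration are retained, and the selenoxide can only eliminate towards C5 because C8 has no hydrogen, which places the alkene at C5=C9.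

Step 7
Reactants: 11 methyl 3,3-dimethoxypropanoate; 12 methyl formate
Product: 14 methyl diformylacetate (methyl 2-formyl-3-hydroxyprop-2-enoate; chelated enol), via sodium enolate 13 (not isolated)
Conditions: NaH, Et2O, 0 °C → rt; then 1 M aq. HCl, 0 °C
Reagents that add atoms: water, O
Why: Crossed Claisen condensation (C-formylation of the ester enolate with methyl formate) followed by acid hydrolysis of the dimethyl acetal gives the diformyl ester, which rests as its hydrogen-bonded enol; no stereocenter is formed.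

Step 8
Reactants: 10 (1R,5S)-5-[(tert-butyldimethylsilyl)oxy]-1-{[(tert-butyldimethylsilyl)oxy]methyl}cyclopent-2-en-1-ol; 14 methyl diformylacetate
Product: 17 methyl (1R,4aS,6S,7R,7aS)-6-[(tert-butyldimethylsilyl)oxy]-7-{[(tert-butyldimethylsilyl)oxy]methyl}-1,7-dihydroxy-1,4a,5,6,7,7a-hexahydrocyclopenta[c]pyran-4-carboxylate, via cyclobutanol photoadduct 15 (not isolated), via enol dialdehyde 16 (not isolated)
Conditions: hν (medium-pressure mercury lamp, Pyrex filter), 14 (4 equiv), degassed CH2Cl2, 0–5 °C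
Reagents that add atoms: none
Why: Light excites the hydrogen-bonded enol 14, which adds stepwise through a 1,4-biradical across C5=C9 to give cyclobutanol 15 (new bonds C4–C5 and C1–C9), and this strained β-hydroxy dicarbonyl undergoes retro-aldol scission of C1–C4 to dialdehyde 16. The closest known reaction type is the de Mayo reaction of methyl diformylacetate with cyclopentenes, an established entry to iridoid lactols. The dihydropyran closes by 6-exo-trig addition of the C3 enol oxygen to the C1 aldehyde, which leaves the C3=C4 vinylogous carbonate in place. C5 and C9 are set together by suprafacial addition to the α face, which carries only the C8 hydroxyl (a possible hydrogen-bond anchor for the enol), whereas the β face is screened by the C10 silyloxymethyl group and the C7 silyl ether; the cis fusion follows from the cyclobutane, and C1 settles as the exo (β) lactol by anomeric equilibration. The step needs facial and orientational selectivity, and the orientation should follow from sterics, the fully substituted enol carbon C4 bonding to C5 (flanked by CH2) and the CH–OH carbon to C9 next to the quaternary C8.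

Step 9
Reactants: 17 methyl (1R,4aS,6S,7R,7aS)-6-[(tert-butyldimethylsilyl)oxy]-7-{[(tert-butyldimethylsilyl)oxy]methyl}-1,7-dihydroxy-1,4a,5,6,7,7a-hexahydrocyclopenta[c]pyran-4-carboxylate
Product: 18 methyl (1S,4aS,6S,7R,7aS)-6-[(tert-butyldimethylsilyl)oxy]-7-{[(tert-butyldimethylsilyl)oxy]methyl}-7-hydroxy-1-[(triethylsilyl)oxy]-1,4a,5,6,7,7a-hexahydrocyclopenta[c]pyran-4-carboxylate
Conditions: TESCl, imidazole, CH2Cl2, 0 °C
Reagents that add atoms: chlorotriethylsilane, CC[Si](Cl)(CC)CC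
Why: Silyl ether formation at the lactol hydroxyl, the most acidic and least hindered OH (the tertiary C8 hydroxyl does not react with a silyl chloride), turns C1 into a base-stable silyl acetal so the masked dialdehyde cannot open during hydride reduction; the exo anomer is expected and C1 is reset later.

Step 10
Reactants: 18 methyl (1S,4aS,6S,7R,7aS)-6-[(tert-butyldimethylsilyl)oxy]-7-{[(tert-butyldimethylsilyl)oxy]methyl}-7-hydroxy-1-[(triethylsilyl)oxy]-1,4a,5,6,7,7a-hexahydrocyclopenta[c]pyran-4-carboxylate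
Product: 19 (1S,4aS,6S,7R,7aS)-6-[(tert-butyldimethylsilyl)oxy]-7-{[(tert-butyldimethylsilyl)oxy]methyl}-4-(hydroxymethyl)-1-[(triethylsilyl)oxy]-1,4a,5,6,7,7a-hexahydrocyclopenta[c]pyran-7-ol
Conditions: iBu2AlH (4 equiv), CH2Cl2, −78 → −40 °C; aq. potassium sodium tartrate
Reagents that add atoms: none
Why: Hydride reduction of the vinylogous carbonate ester to the primary allylic alcohol with a dialkylaluminium hydride at low temperature (one equivalent is consumed by the C8 hydroxyl) leaves the silyl acetal, the silyl ethers and all stereocenters unchanged.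

Step 11
Reactants: 19 (1S,4aS,6S,7R,7aS)-6-[(tert-butyldimethylsilyl)oxy]-7-{[(tert-butyldimethylsilyl)oxy]methyl}-4-(hydroxymethyl)-1-[(triethylsilyl)oxy]-1,4a,5,6,7,7a-hexahydrocyclopenta[c]pyran-7-ol
Product: 20 (1S,4aS,6S,7R,7aS)-6-[(tert-butyldimethylsilyl)oxy]-7-{[(tert-butyldimethylsilyl)oxy]methyl}-4-{[(tert-butyldiphenylsilyl)oxy]methyl}-1-[(triethylsilyl)oxy]-1,4a,5,6,7,7a-hexahydrocyclopenta[c]pyran-7-ol
Conditions: TBDPSCl, imidazole, CH2Cl2, 0 °C → rt
Reagents that add atoms: tert-butyl(chloro)diphenylsilane, CC(C)(C)[Si](Cl)(c1ccccc1)c1ccccc1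
Why: Silyl ether formation at the new primary allylic hydroxyl with a bulky fluoride-labile group that should outlast both later selective desilylations and keeps the C11 oxygen from being acylated; the tertiary alcohol is too hindered to react.

Step 12
Reactants: 20 (1S,4aS,6S,7R,7aS)-6-[(tert-butyldimethylsilyl)oxy]-7-{[(tert-butyldimethylsilyl)oxy]methyl}-4-{[(tert-butyldiphenylsilyl)oxy]methyl}-1-[(triethylsilyl)oxy]-1,4a,5,6,7,7a-hexahydrocyclopenta[c]pyran-7-ol
Product: 21 (1R,4aS,6S,7R,7aS)-6-[(tert-butyldimethylsilyl)oxy]-7-{[(tert-butyldimethylsilyl)oxy]methyl}-4-{[(tert-butyldiphenylsilyl)oxy]methyl}-1,4a,5,6,7,7a-hexahydrocyclopenta[c]pyran-1,7-diol (used crude)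
Conditions: Bu4NF/AcOH (1:1), THF, −20 → 0 °C
Reagents that add atoms: none
Why: Chemoselective fluoride desilylation: under acetic acid buffering the anomeric triethylsilyl ether, with the lactol oxygen as the best leaving group and the least hindered silicon, should cleave well before the alkyl TBS and TBDPS ethers, and the lactol equilibrates to the exo (1β) anomer.

Step 13
Reactants: 21 (1R,4aS,6S,7R,7aS)-6-[(tert-butyldimethylsilyl)oxy]-7-{[(tert-butyldimethylsilyl)oxy]methyl}-4-{[(tert-butyldiphenylsilyl)oxy]methyl}-1,4a,5,6,7,7a-hexahydrocyclopenta[c]pyran-1,7-diol; 22 (3S)-3-methylpentanoic acid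
Product: 23 (1S,4aS,6S,7R,7aS)-6-[(tert-butyldimethylsilyl)oxy]-7-{[(tert-butyldimethylsilyl)oxy]methyl}-4-{[(tert-butyldiphenylsilyl)oxy]methyl}-7-hydroxy-1,4a,5,6,7,7a-hexahydrocyclopenta[c]pyran-1-yl (3S)-3-methylpentanoate
Conditions: DCC, DMAP (cat.), CH2Cl2, −20 → 0 °C
Reagents that add atoms: none
Why: Steglich esterification of the lactol hydroxyl: the anomers interconvert under the conditions and the exo (β) hydroxyl, trans to the C9–C8 bond and favoured by the anomeric effect, should be acylated, setting C1 as (1S) by substrate control while the tertiary C8 hydroxyl stays free.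

Step 14
Reactants: 23 (1S,4aS,6S,7R,7aS)-6-[(tert-butyldimethylsilyl)oxy]-7-{[(tert-butyldimethylsilyl)oxy]methyl}-4-{[(tert-butyldiphenylsilyl)oxy]methyl}-7-hydroxy-1,4a,5,6,7,7a-hexahydrocyclopenta[c]pyran-1-yl (3S)-3-methylpentanoate
Product: 24 (1S,4aS,6S,7R,7aS)-6-[(tert-butyldimethylsilyl)oxy]-4-{[(tert-butyldiphenylsilyl)oxy]methyl}-7-hydroxy-7-(hydroxymethyl)-1,4a,5,6,7,7a-hexahydrocyclopenta[c]pyran-1-yl (3S)-3-methylpentanoate
Conditions: HF·pyridine, pyridine, THF, 0 °C
Reagents that add atoms: none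
Why: Chemoselective desilylation with pyridine-buffered HF·pyridine, which removes a primary TBS ether well before a hindered secondary TBS or a primary TBDPS ether and is neither basic enough to cleave the acylal nor acidic enough to ionise the enol ether.

Step 15
Reactants: 25 p-coumaric acid [(2E)-3-(4-hydroxyphenyl)prop-2-enoic acid]
Product: 27 (2E)-3-{4-[(tert-butyldimethylsilyl)oxy]phenyl}prop-2-enoic acid, via silyl ester 26 (not isolated)
Conditions: TBSCl (2.2 equiv), imidazole, DMF, rt; then AcOH/THF/H2O, rt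
Reagents that add atoms: tert-butyldimethylsilyl chloride, CC(C)(C)[Si](C)(C)Cl
Why: Silylation of both the phenol and the carboxyl group followed by selective hydrolysis of the far more labile silyl ester gives the phenol-protected acid with the E alkene unchanged; no stereocenter is involved.

Step 16
Reactants: 24 (1S,4aS,6S,7R,7aS)-6-[(tert-butyldimethylsilyl)oxy]-4-{[(tert-butyldiphenylsilyl)oxy]methyl}-7-hydroxy-7-(hydroxymethyl)-1,4a,5,6,7,7a-hexahydrocyclopenta[c]pyran-1-yl (3S)-3-methylpentanoate; 27 (2E)-3-{4-[(tert-butyldimethylsilyl)oxy]phenyl}prop-2-enoic acid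
Product: 28 [(1S,4aS,6S,7R,7aS)-6-[(tert-butyldimethylsilyl)oxy]-4-{[(tert-butyldiphenylsilyl)oxy]methyl}-7-hydroxy-1-{[(3S)-3-methylpentanoyl]oxy}-1,4a,5,6,7,7a-hexahydrocyclopenta[c]pyran-7-yl]methyl (2E)-3-{4-[(tert-butyldimethylsilyl)oxy]phenyl}prop-2-enoate
Conditions: DCC, DMAP (cat.), CH2Cl2, 0 °C → rt
Reagents that add atoms: none
Why: Steglich esterification of the only reactive hydroxyl, the primary C10–OH (the C8 hydroxyl is tertiary), with the phenol-protected cinnamic acid; no stereocenter is affected and the E geometry is retained.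

Step 17
Reactants: 28 [(1S,4aS,6S,7R,7aS)-6-[(tert-butyldimethylsilyl)oxy]-4-{[(tert-butyldiphenylsilyl)oxy]methyl}-7-hydroxy-1-{[(3S)-3-methylpentanoyl]oxy}-1,4a,5,6,7,7a-hexahydrocyclopenta[c]pyran-7-yl]methyl (2E)-3-{4-[(tert-butyldimethylsilyl)oxy]phenyl}prop-2-enoate
Product: 29 [(1S,4aS,6S,7R,7aS)-6,7-dihydroxy-4-(hydroxymethyl)-1-{[(3S)-3-methylpentanoyl]oxy}-1,4a,5,6,7,7a-hexahydrocyclopenta[c]pyran-7-yl]methyl (2E)-3-(4-hydroxyphenyl)prop-2-enoate (CNP0241834.1)
Conditions: Bu4NF/AcOH (1:1, excess), THF, 0 °C → rt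
Reagents that add atoms: none
Why: Global fluoride desilylation buffered with acetic acid removes the secondary TBS, primary TBDPS and aryl TBS ethers without the basicity that would cause acyl migration or acylal cleavage and without the acidity that would ionise the C11 allylic enol ether, leaving all six stereocenters as set.

**Compound list**

1 | cyclopent-2-en-1-one | O=C1CCC=C1 | starting material
2 | formaldehyde (37% aqueous) | C=O | starting material
3 | 2-(hydroxymethyl)cyclopent-2-en-1-one | O=C1CCC=C1CO | intermediate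
4 | 2-{[(tert-butyldimethylsilyl)oxy]methyl}cyclopent-2-en-1-one | O=C1CCC=C1CO[Si](C)(C)C(C)(C)C | intermediate
5 | (1S)-2-{[(tert-butyldimethylsilyl)oxy]methyl}cyclopent-2-en-1-ol | O[C@H]1CCC=C1CO[Si](C)(C)C(C)(C)C | intermediate
6 | (1S)-1-[(tert-butyldimethylsilyl)oxy]-2-{[(tert-butyldimethylsilyl)oxy]methyl}cyclopent-2-ene | CC(C)(C)[Si](C)(C)O[C@H]1CCC=C1CO[Si](C)(C)C(C)(C)C | intermediate
7 | (1S,2S,5S)-2-[(tert-butyldimethylsilyl)oxy]-1-{[(tert-butyldimethylsilyl)oxy]methyl}-6-oxabicyclo[3.1.0]hexane (epoxide oxygen anti to the C7 silyl ether) | CC(C)(C)[Si](C)(C)O[C@H]1CC[C@@H]2O[C@]12CO[Si](C)(C)C(C)(C)C | intermediate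
8 | (1R,2R,5S)-5-[(tert-butyldimethylsilyl)oxy]-1-{[(tert-butyldimethylsilyl)oxy]methyl}-2-(phenylselanyl)cyclopentan-1-ol | CC(C)(C)[Si](C)(C)O[C@H]1CC[C@@H]([Se]c2ccccc2)[C@@]1(O)CO[Si](C)(C)C(C)(C)C | intermediate
9 | Se-oxide of 8 (selenoxide; configuration at selenium undefined) | CC(C)(C)[Si](C)(C)O[C@H]1CC[C@@H]([Se](=O)c2ccccc2)[C@@]1(O)CO[Si](C)(C)C(C)(C)C | intermediate
10 | (1R,5S)-5-[(tert-butyldimethylsilyl)oxy]-1-{[(tert-butyldimethylsilyl)oxy]methyl}cyclopent-2-en-1-ol (key-step precursor) | CC(C)(C)[Si](C)(C)O[C@H]1CC=C[C@@]1(O)CO[Si](C)(C)C(C)(C)C | intermediate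
11 | methyl 3,3-dimethoxypropanoate | COC(OC)CC(=O)OC | starting material
12 | methyl formate | COC=O | starting material
13 | sodium enolate of methyl 2-formyl-3,3-dimethoxypropanoate | [Na+].[O-]C=C(C(OC)OC)C(=O)OC | intermediate
14 | methyl diformylacetate (methyl 2-formyl-3-hydroxyprop-2-enoate, chelated enol) | O=CC(=CO)C(=O)OC | intermediate
15 | cyclobutanol photoadduct: cis-fused bicyclo[3.2.0]heptane with the cyclobutane C4–C5–C9–C1 on the α face, CHO and CO2Me on C4, OH on C1 (C1 and C4 configuration undefined), C7 and C8 as in 10 | O=CC1(C(=O)OC)C(O)[C@H]2[C@@H]1C[C@H](O[Si](C)(C)C(C)(C)C)[C@]2(O)CO[Si](C)(C)C(C)(C)C | intermediate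
16 | ring-opened 1,5-dialdehyde as its C3 enol: cyclopentane with formyl (C1) on C9 and the C(CO2Me)=CHOH unit on C5, cis to each other, C7 and C8 as in 10 | O=C[C@H]1[C@@H](C(=CO)C(=O)OC)C[C@H](O[Si](C)(C)C(C)(C)C)[C@]1(O)CO[Si](C)(C)C(C)(C)C | intermediate
17 | methyl (1R,4aS,6S,7R,7aS)-6-[(tert-butyldimethylsilyl)oxy]-7-{[(tert-butyldimethylsilyl)oxy]methyl}-1,7-dihydroxy-1,4a,5,6,7,7a-hexahydrocyclopenta[c]pyran-4-carboxylate (key-step product) | O[C@@H]1OC=C(C(=O)OC)[C@H]2C[C@H](O[Si](C)(C)C(C)(C)C)[C@](O)(CO[Si](C)(C)C(C)(C)C)[C@@H]12 | intermediate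
18 | methyl (1S,4aS,6S,7R,7aS)-6-[(tert-butyldimethylsilyl)oxy]-7-{[(tert-butyldimethylsilyl)oxy]methyl}-7-hydroxy-1-[(triethylsilyl)oxy]-1,4a,5,6,7,7a-hexahydrocyclopenta[c]pyran-4-carboxylate | CC[Si](CC)(CC)O[C@@H]1OC=C(C(=O)OC)[C@H]2C[C@H](O[Si](C)(C)C(C)(C)C)[C@](O)(CO[Si](C)(C)C(C)(C)C)[C@@H]12 | intermediate
19 | (1S,4aS,6S,7R,7aS)-6-[(tert-butyldimethylsilyl)oxy]-7-{[(tert-butyldimethylsilyl)oxy]methyl}-4-(hydroxymethyl)-1-[(triethylsilyl)oxy]-1,4a,5,6,7,7a-hexahydrocyclopenta[c]pyran-7-ol | CC[Si](CC)(CC)O[C@@H]1OC=C(CO)[C@H]2C[C@H](O[Si](C)(C)C(C)(C)C)[C@](O)(CO[Si](C)(C)C(C)(C)C)[C@@H]12 | intermediate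
20 | (1S,4aS,6S,7R,7aS)-6-[(tert-butyldimethylsilyl)oxy]-7-{[(tert-butyldimethylsilyl)oxy]methyl}-4-{[(tert-butyldiphenylsilyl)oxy]methyl}-1-[(triethylsilyl)oxy]-1,4a,5,6,7,7a-hexahydrocyclopenta[c]pyran-7-ol | CC[Si](CC)(CC)O[C@@H]1OC=C(CO[Si](c3ccccc3)(c3ccccc3)C(C)(C)C)[C@H]2C[C@H](O[Si](C)(C)C(C)(C)C)[C@](O)(CO[Si](C)(C)C(C)(C)C)[C@@H]12 | intermediate
21 | (1R,4aS,6S,7R,7aS)-6-[(tert-butyldimethylsilyl)oxy]-7-{[(tert-butyldimethylsilyl)oxy]methyl}-4-{[(tert-butyldiphenylsilyl)oxy]methyl}-1,4a,5,6,7,7a-hexahydrocyclopenta[c]pyran-1,7-diol | O[C@@H]1OC=C(CO[Si](c3ccccc3)(c3ccccc3)C(C)(C)C)[C@H]2C[C@H](O[Si](C)(C)C(C)(C)C)[C@](O)(CO[Si](C)(C)C(C)(C)C)[C@@H]12 | intermediate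
22 | (3S)-3-methylpentanoic acid | CC[C@H](C)CC(=O)O | starting material
23 | (1S,4aS,6S,7R,7aS)-6-[(tert-butyldimethylsilyl)oxy]-7-{[(tert-butyldimethylsilyl)oxy]methyl}-4-{[(tert-butyldiphenylsilyl)oxy]methyl}-7-hydroxy-1,4a,5,6,7,7a-hexahydrocyclopenta[c]pyran-1-yl (3S)-3-methylpentanoate | CC[C@H](C)CC(=O)O[C@@H]1OC=C(CO[Si](c3ccccc3)(c3ccccc3)C(C)(C)C)[C@H]2C[C@H](O[Si](C)(C)C(C)(C)C)[C@](O)(CO[Si](C)(C)C(C)(C)C)[C@@H]12 | intermediate
24 | (1S,4aS,6S,7R,7aS)-6-[(tert-butyldimethylsilyl)oxy]-4-{[(tert-butyldiphenylsilyl)oxy]methyl}-7-hydroxy-7-(hydroxymethyl)-1,4a,5,6,7,7a-hexahydrocyclopenta[c]pyran-1-yl (3S)-3-methylpentanoate | CC[C@H](C)CC(=O)O[C@@H]1OC=C(CO[Si](c3ccccc3)(c3ccccc3)C(C)(C)C)[C@H]2C[C@H](O[Si](C)(C)C(C)(C)C)[C@](O)(CO)[C@@H]12 | intermediate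
25 | p-coumaric acid [(2E)-3-(4-hydroxyphenyl)prop-2-enoic acid] | O=C(O)/C=C/c1ccc(O)cc1 | starting material
26 | tert-butyldimethylsilyl (2E)-3-{4-[(tert-butyldimethylsilyl)oxy]phenyl}prop-2-enoate | CC(C)(C)[Si](C)(C)OC(=O)/C=C/c1ccc(O[Si](C)(C)C(C)(C)C)cc1 | intermediate
27 | (2E)-3-{4-[(tert-butyldimethylsilyl)oxy]phenyl}prop-2-enoic acid | O=C(O)/C=C/c1ccc(O[Si](C)(C)C(C)(C)C)cc1 | intermediate
28 | [(1S,4aS,6S,7R,7aS)-6-[(tert-butyldimethylsilyl)oxy]-4-{[(tert-butyldiphenylsilyl)oxy]methyl}-7-hydroxy-1-{[(3S)-3-methylpentanoyl]oxy}-1,4a,5,6,7,7a-hexahydrocyclopenta[c]pyran-7-yl]methyl (2E)-3-{4-[(tert-butyldimethylsilyl)oxy]phenyl}prop-2-enoate | CC[C@H](C)CC(=O)O[C@@H]1OC=C(CO[Si](c3ccccc3)(c3ccccc3)C(C)(C)C)[C@H]2C[C@H](O[Si](C)(C)C(C)(C)C)[C@](O)(COC(=O)/C=C/c3ccc(O[Si](C)(C)C(C)(C)C)cc3)[C@@H]12 | intermediate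
29 | [(1S,4aS,6S,7R,7aS)-6,7-dihydroxy-4-(hydroxymethyl)-1-{[(3S)-3-methylpentanoyl]oxy}-1,4a,5,6,7,7a-hexahydrocyclopenta[c]pyran-7-yl]methyl (2E)-3-(4-hydroxyphenyl)prop-2-enoate (CNP0241834.1) | CC[C@H](C)CC(=O)O[C@@H]1OC=C(CO)[C@H]2C[C@H](O)[C@](O)(COC(=O)/C=C/c3ccc(O)cc3)[C@@H]12 | target

**Count and risks**

Total step count: 17. Longest linear sequence: 15 steps (steps 1–6, 8–14, 16 and 17); steps 7 and 15 are one-step side branches.

Steps most likely to fail:

1. Step 8. The flexible bis-silyl ether may not discriminate the two faces well enough, so that part of the cycloaddition occurs on the β face, and conversion may be low because C9 sits next to a quaternary carbon. The fallback locks O7 and O10 into a cis-fused six-membered silylene so that the β face becomes the concave face of a bicycle. It sets out from 10: Bu4NF in THF should give (1R,5S)-1-(hydroxymethyl)cyclopent-2-ene-1,5-diol F1; tBu2Si(OTf)2 with 2,6-lutidine should bridge the 1,3-diol, leaving the tertiary hydroxyl free, to give the 7,10-O-(di-tert-butylsilylene) cyclopentenol F2; the same photocycloaddition and retro-aldol with 14 should give the silylene-bridged lactol ester F3; HF·pyridine should remove the silylene to give the tetrahydroxy ester F4; exhaustive silylation with TBSCl and imidazole at the C1, C7 and C10 hydroxyls should give the tris-TBS ester F5; buffered Bu4NF/AcOH at −20 °C should then remove only the anomeric silyl group, and the route is rejoined at 17.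

2. Step 12. Once the C4 ester is gone, the free lactol may open to the dialdehyde, whose enol tautomerises irreversibly and can eliminate or condense before it is acylated; the anomer ratio is also uncontrolled at this point. The fallback never liberates the lactol. It sets out from 20 and 22: DCC (0.5 equiv) should convert 22 into (3S)-3-methylpentanoic anhydride F6, and slow addition of Bu4NF at −78 °C to 20 in the presence of F6 should acylate the C1 alkoxide as it is released (fluoride-triggered direct conversion of a silyl ether into an ester). The route is rejoined at 23.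

3. Step 17. The hindered secondary C7 silyl ether may cleave slowly, and long fluoride exposure invites migration of the coumaroyl group from O10 to O7, loss of the C1 acylal or ionisation at C11. The fallback stages the deprotection. It sets out from 23: extended HF·pyridine (0 °C → rt) should remove both the O10 and O7 TBS ethers to give the C7,C8,C10-triol 1-ester F7; Steglich acylation with 27 at −20 °C should select the primary C10 hydroxyl over the hindered secondary C7 hydroxyl and give the C7-hydroxy coumarate F8; brief buffered Bu4NF/AcOH then only has to remove the primary TBDPS and aryl TBS ethers, and the route is rejoined at 29.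

**Further compounds**

F1 | step 8 | (1R,5S)-1-(hydroxymethyl)cyclopent-2-ene-1,5-diol | O[C@H]1CC=C[C@@]1(O)CO
F2 | step 8 | 7,10-O-(di-tert-butylsilylene) derivative of F1 [(4aR,7aS)-2,2-di-tert-butyl-4,7-dihydro-7aH-cyclopenta[d][1,3,2]dioxasilin-4a-ol] | CC(C)(C)[Si]1(C(C)(C)C)OC[C@]2(O)C=CC[C@@H]2O1
F3 | step 8 | 7,10-O-(di-tert-butylsilylene) analogue of lactol 17 (1-hydroxy, 8-hydroxy, C11 methyl ester) | O[C@@H]1OC=C(C(=O)OC)[C@H]2C[C@@H]3O[Si](C(C)(C)C)(C(C)(C)C)OC[C@]3(O)[C@@H]12
F4 | step 8 | methyl (1R,4aS,6S,7R,7aS)-1,6,7-trihydroxy-7-(hydroxymethyl)-1,4a,5,6,7,7a-hexahydrocyclopenta[c]pyran-4-carboxylate | O[C@@H]1OC=C(C(=O)OC)[C@H]2C[C@H](O)[C@](O)(CO)[C@@H]12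
F5 | step 8 | methyl (1S,4aS,6S,7R,7aS)-1,6-bis[(tert-butyldimethylsilyl)oxy]-7-{[(tert-butyldimethylsilyl)oxy]methyl}-7-hydroxy-1,4a,5,6,7,7a-hexahydrocyclopenta[c]pyran-4-carboxylate | CC(C)(C)[Si](C)(C)O[C@@H]1OC=C(C(=O)OC)[C@H]2C[C@H](O[Si](C)(C)C(C)(C)C)[C@](O)(CO[Si](C)(C)C(C)(C)C)[C@@H]12
F6 | step 12 | (3S)-3-methylpentanoic anhydride | CC[C@H](C)CC(=O)OC(=O)C[C@@H](C)CC
F7 | step 17 | (1S,4aS,6S,7R,7aS)-4-{[(tert-butyldiphenylsilyl)oxy]methyl}-6,7-dihydroxy-7-(hydroxymethyl)-1,4a,5,6,7,7a-hexahydrocyclopenta[c]pyran-1-yl (3S)-3-methylpentanoate | CC[C@H](C)CC(=O)O[C@@H]1OC=C(CO[Si](c3ccccc3)(c3ccccc3)C(C)(C)C)[C@H]2C[C@H](O)[C@](O)(CO)[C@@H]12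
F8 | step 17 | [(1S,4aS,6S,7R,7aS)-4-{[(tert-butyldiphenylsilyl)oxy]methyl}-6,7-dihydroxy-1-{[(3S)-3-methylpentanoyl]oxy}-1,4a,5,6,7,7a-hexahydrocyclopenta[c]pyran-7-yl]methyl (2E)-3-{4-[(tert-butyldimethylsilyl)oxy]phenyl}prop-2-enoate | CC[C@H](C)CC(=O)O[C@@H]1OC=C(CO[Si](c3ccccc3)(c3ccccc3)C(C)(C)C)[C@H]2C[C@H](O)[C@](O)(COC(=O)/C=C/c3ccc(O[Si](C)(C)C(C)(C)C)cc3)[C@@H]12
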